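The flavone is cut at the C2–C1' bond between ring C and ring B. A palladium-catalysed oxidative boron-Heck arylation forges this bond in one operation at the C2–H of a preformed chromone. It uses the polarity of the O1–C2=C3–C4=O enone (C2 is the β-carbon) and the fact that C1' is the only ring B carbon flanked by two C–H positions, so that iridium-catalysed borylation places boron there. The precursors are 5,8-dimethoxy-7-(methoxymethoxy)chromone and the ring B pinacol boronate; the same boronate, oxidised and methylated, also supplies ring A. All three phenols travel as methoxymethyl ethers and are released together by acid.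

Key step: step 8

Remark: O7 is carried as a methoxymethyl (MOM) ether instead of a benzyl ether; no bond of the key step changes, and one acid treatment then completes the synthesis.

Step 1
Reactants: 1 2-methoxyresorcinol (2-methoxybenzene-1,3-diol)
Product: 2 2-methoxy-1,3-bis(methoxymethoxy)benzene
Conditions: NaH (2.4 equiv), MOMCl (2.4 equiv), DMF, 0 °C to rt
Reagents that add atoms: chloromethyl methyl ether, COCCl
Why: Williamson-type O-alkylation of both sodium phenoxides by the reactive α-chloro ether should give the bis-acetal, which is base-stable, directs metalation later and is removed by acid.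

Step 2
Reactants: 2 2-methoxy-1,3-bis(methoxymethoxy)benzene; 3 bis(pinacolato)diboron
Product: 4 2-[4-methoxy-3,5-bis(methoxymethoxy)phenyl]-4,4,5,5-tetramethyl-1,3,2-dioxaborolane
Conditions: [Ir(OMe)(cod)]2 (1.5 mol %), 4,4'-di-tert-butyl-2,2'-bipyridine (3 mol %), 3 (1.0 equiv), THF, 65 °C
Reagents that add atoms: none
Why: Iridium-catalysed aromatic C–H borylation is sterically controlled, so boron should enter at C5 of 2, the only C–H with no ortho substituent.

Step 3
Reactants: 4 2-[4-methoxy-3,5-bis(methoxymethoxy)phenyl]-4,4,5,5-tetramethyl-1,3,2-dioxaborolane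
Product: 5 4-methoxy-3,5-bis(methoxymethoxy)phenol
Conditions: 30% H2O2, aq. NaOH, THF, 0 °C; then aq. Na2S2O3, adjust to pH 7
Reagents that add atoms: hydrogen peroxide, OO
Why: Oxidation of an arylboronate, in which hydroperoxide adds to boron and the aryl group shifts from boron to oxygen, should give the phenol while the base-stable MOM ethers stay intact.

Step 4
Reactants: 5 4-methoxy-3,5-bis(methoxymethoxy)phenol
Product: 6 2,5-dimethoxy-1,3-bis(methoxymethoxy)benzene
Conditions: MeI, K2CO3, acetone, 50 °C
Reagents that add atoms: iodomethane, CI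
Why: Williamson ether synthesis on the only free phenol should install the methoxy group that becomes 5-OMe of ring A.

Step 5
Reactants: 6 2,5-dimethoxy-1,3-bis(methoxymethoxy)benzene; 7 N-methoxy-N-methylacetamide
Product: 10 1-[3,6-dimethoxy-2,4-bis(methoxymethoxy)phenyl]ethan-1-one, via aryllithium 8 (not isolated), via lithium hemiaminal alkoxide 9 (not isolated)
Conditions: n-BuLi (1.1 equiv), TMEDA, THF, 0 °C; then 7, −78 °C to 0 °C; aq. NH4Cl
Reagents that add atoms: none
Why: Directed ortho-metalation at a C–H flanked by OMOM and OMe (the two aromatic C–H positions are equivalent by symmetry) followed by Weinreb ketone synthesis should give the methyl ketone, because the chelated tetrahedral adduct blocks a second addition.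

Step 6
Reactants: 10 1-[3,6-dimethoxy-2,4-bis(methoxymethoxy)phenyl]ethan-1-one; 11 N,N-dimethylformamide dimethyl acetal
Product: 14 7-hydroxy-5,8-dimethoxy-4H-chromen-4-one, via MOM-protected enaminone 12 (not isolated), via dihydroxy enaminone 13 (not isolated)
Conditions: 11 (3 equiv), PhMe, 105 °C; evaporate; then 2 M HCl in MeOH, 60 °C
Reagents that add atoms: none
Why: Aminomethylenation of the methyl ketone gives the E-enaminone, and methanolic acid then transfers both MOM groups to the solvent so that the freed 2-hydroxyl closes ring C by 6-endo addition–elimination at the enaminone β-carbon with loss of dimethylamine (enaminone chromone synthesis).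

Step 7
Reactants: 14 7-hydroxy-5,8-dimethoxy-4H-chromen-4-one
Product: 15 5,8-dimethoxy-7-(methoxymethoxy)-4H-chromen-4-one
Conditions: MOMCl (1.3 equiv), K2CO3, DMF, 0 °C to rt
Reagents that add atoms: chloromethyl methyl ether, COCCl
Why: The 7-hydroxyl is an acidic vinylogous acid and the only nucleophile present, so Williamson-type O-alkylation should give the MOM ether cleanly.

Step 8
Reactants: 15 5,8-dimethoxy-7-(methoxymethoxy)-4H-chromen-4-one; 4 2-[4-methoxy-3,5-bis(methoxymethoxy)phenyl]-4,4,5,5-tetramethyl-1,3,2-dioxaborolane
Product: 16 5,8-dimethoxy-7-(methoxymethoxy)-2-[4-methoxy-3,5-bis(methoxymethoxy)phenyl]-4H-chromen-4-one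
Conditions: Pd(O2CCF3)2 (15 mol %), 5-nitro-1,10-phenanthroline (20 mol %), 4 (2.5 equiv), O2 (1 atm), DMSO, 100 °C
Reagents that add atoms: none
Why: Boron-to-palladium transfer of the ring B aryl group from 4 onto phenanthroline-ligated divalent palladium is followed by syn migratory insertion of the C2=C3 bond of 15, the aryl carbon bonding to C2 and the metal to C3. Because the C2 hydrogen then lies anti to the metal, the C3-bound species must pass through its oxygen-bound enolate before syn β-hydride elimination regenerates the 4-pyranone, and O2 in DMSO reoxidises zerovalent palladium to divalent palladium. The closest known reaction type is the oxidative boron-Heck arylation of chromones and other cyclic enones with arylboron reagents, a relative of palladium-catalysed conjugate addition followed by dehydrogenation. No ring is closed and no stereocentre is formed, since C2 ends sp2. The step needs C2 rather than C3 arylation, secured by the polarity of the O1–C2=C3–C4=O vinylogous ester (the aryl group migrates to the β-carbon and palladium sits α to the carbonyl), and a single ring B regioisomer, secured because boron already marks C1'. The 2-aryl product is a β,β-disubstituted enone that resists a second arylation, and a MOM group lost in the warm, weakly acidic medium costs nothing because step 9 removes them all.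

Step 9
Reactants: 16 5,8-dimethoxy-7-(methoxymethoxy)-2-[4-methoxy-3,5-bis(methoxymethoxy)phenyl]-4H-chromen-4-one
Product: 17 2-(3,5-dihydroxy-4-methoxyphenyl)-7-hydroxy-5,8-dimethoxy-4H-chromen-4-one
Conditions: 2 M HCl in MeOH, THF co-solvent, 50 °C
Reagents that add atoms: none
Why: Acid-catalysed acetal exchange should transfer all three MOM groups to methanol, while the aryl methyl ethers (including 5-OMe next to the carbonyl) and the pyranone are inert to methanolic HCl.

Compound list
1 | 2-methoxyresorcinol (2-methoxybenzene-1,3-diol) | COc1c(O)cccc1O | starting material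
2 | 2-methoxy-1,3-bis(methoxymethoxy)benzene | COCOc1cccc(OCOC)c1OC | intermediate
3 | bis(pinacolato)diboron | CC1(C)OB(OC1(C)C)B1OC(C)(C)C(C)(C)O1 | starting material
4 | 2-[4-methoxy-3,5-bis(methoxymethoxy)phenyl]-4,4,5,5-tetramethyl-1,3,2-dioxaborolane | COCOc1cc(B2OC(C)(C)C(C)(C)O2)cc(OCOC)c1OC | intermediate
5 | 4-methoxy-3,5-bis(methoxymethoxy)phenol | COCOc1cc(O)cc(OCOC)c1OC | intermediate
6 | 2,5-dimethoxy-1,3-bis(methoxymethoxy)benzene | COCOc1cc(OC)cc(OCOC)c1OC | intermediate
7 | N-methoxy-N-methylacetamide | CC(=O)N(C)OC | starting material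
8 | [3,6-dimethoxy-2,4-bis(methoxymethoxy)phenyl]lithium (formed in the flask) | COCOc1cc(OC)c([Li])c(OCOC)c1OC | intermediate
9 | lithium 1-[3,6-dimethoxy-2,4-bis(methoxymethoxy)phenyl]-1-[methoxy(methyl)amino]ethan-1-olate (racemic, formed in the flask) | COCOc1cc(OC)c(C(C)(O[Li])N(C)OC)c(OCOC)c1OC | intermediate
10 | 1-[3,6-dimethoxy-2,4-bis(methoxymethoxy)phenyl]ethan-1-one | CC(=O)c1c(OCOC)c(OC)c(OCOC)cc1OC | intermediate
11 | N,N-dimethylformamide dimethyl acetal | COC(OC)N(C)C | starting material
12 | (E)-3-(dimethylamino)-1-[3,6-dimethoxy-2,4-bis(methoxymethoxy)phenyl]prop-2-en-1-one (formed in the flask) | CN(C)/C=C/C(=O)c1c(OCOC)c(OC)c(OCOC)cc1OC | intermediate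
13 | (E)-1-(2,4-dihydroxy-3,6-dimethoxyphenyl)-3-(dimethylamino)prop-2-en-1-one (formed in the flask) | CN(C)/C=C/C(=O)c1c(O)c(OC)c(O)cc1OC | intermediate
14 | 7-hydroxy-5,8-dimethoxy-4H-chromen-4-one | COc1cc(O)c(OC)c2occc(=O)c12 | intermediate
15 | 5,8-dimethoxy-7-(methoxymethoxy)-4H-chromen-4-one | COc1cc(OCOC)c(OC)c2occc(=O)c12 | intermediate
16 | 5,8-dimethoxy-7-(methoxymethoxy)-2-[4-methoxy-3,5-bis(methoxymethoxy)phenyl]-4H-chromen-4-one | COc1cc(OCOC)c(OC)c2oc(-c3cc(OCOC)c(OC)c(OCOC)c3)cc(=O)c12 | intermediate
17 | 2-(3,5-dihydroxy-4-methoxyphenyl)-7-hydroxy-5,8-dimethoxy-4H-chromen-4-one | COc1c(O)cc(-c2cc(=O)c3c(OC)cc(O)c(OC)c3o2)cc1O | target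

Total step count: 9.
Longest linear sequence: 9 steps (1 → 2 → 4 → 5 → 6 → 10 → 14 → 15 → 16 → 17). Boronate 4 is drawn from this one line twice, for step 3 and for step 8.

Steps most likely to fail

Step 8. The electron-rich boronate may be consumed by protodeboronation or oxidative homocoupling faster than the aryl–palladium species inserts into the electron-rich, trioxygenated chromone. Turnover may also stall before β-hydride elimination, leaving the saturated C2–C3 compound. The fallback builds ring C last and sets out from ketone 10. Its lithium enolate (LiN(SiMe3)2, THF, −78 °C to rt) would undergo crossed Claisen condensation with methyl 4-methoxy-3,5-bis(methoxymethoxy)benzoate F1, made from commercial methyl 3,5-dihydroxy-4-methoxybenzoate with MOMCl and K2CO3. This should give 1-[3,6-dimethoxy-2,4-bis(methoxymethoxy)phenyl]-3-[4-methoxy-3,5-bis(methoxymethoxy)phenyl]propane-1,3-dione F2. Warm methanolic HCl would then remove all four MOM groups to give 1-(2,4-dihydroxy-3,6-dimethoxyphenyl)-3-(3,5-dihydroxy-4-methoxyphenyl)propane-1,3-dione F3 in the flask. Its only ortho hydroxyl cyclodehydrates onto the ring B carbonyl (the closing stage of a Baker–Venkataraman flavone synthesis), and the sequence comes back to the route at 17.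

Step 5. The hindered aryllithium may act as a base toward the α-hydrogens of the amide instead of adding to its carbonyl, returning 6, or the metalation may stay incomplete. The fallback replaces metalation by electrophilic aromatic substitution and sets out from 6. Methanolic HCl would release 2,5-dimethoxybenzene-1,3-diol F4. Friedel–Crafts (Nencki-type) C-acetylation with AcOH and BF3·OEt2 at 80 °C can only strike the two symmetry-equivalent ring positions and should give 1-(2,4-dihydroxy-3,6-dimethoxyphenyl)ethan-1-one F5. Condensation with a near-stoichiometric amount of 11 and acid closure as in step 6 would pass through 13 and come back to the route at 14.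

Step 6. Condensation at the doubly ortho-substituted acetyl group may be sluggish, or the aminomethylene unit may be lost by solvolysis before the phenol is unmasked and closes. The fallback introduces the one-carbon unit at the oxygen level and sets out from 10. Claisen formylation with HCO2Et and NaH in THF should give 3-[3,6-dimethoxy-2,4-bis(methoxymethoxy)phenyl]-3-oxopropanal F6, handled as its enol. Methanolic HCl would unmask 3-(2,4-dihydroxy-3,6-dimethoxyphenyl)-3-oxopropanal F7 in the flask, which cyclodehydrates in the classical chromone closure and comes back to the route at 14.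

Further compounds
F1 | step 8 | methyl 4-methoxy-3,5-bis(methoxymethoxy)benzoate | COC(=O)c1cc(OCOC)c(OC)c(OCOC)c1
F2 | step 8 | 1-[3,6-dimethoxy-2,4-bis(methoxymethoxy)phenyl]-3-[4-methoxy-3,5-bis(methoxymethoxy)phenyl]propane-1,3-dione | COCOc1cc(OC)c(C(=O)CC(=O)c2cc(OCOC)c(OC)c(OCOC)c2)c(OCOC)c1OC
F3 | step 8 | 1-(2,4-dihydroxy-3,6-dimethoxyphenyl)-3-(3,5-dihydroxy-4-methoxyphenyl)propane-1,3-dione | COc1cc(O)c(OC)c(O)c1C(=O)CC(=O)c1cc(O)c(OC)c(O)c1
F4 | step 5 | 2,5-dimethoxybenzene-1,3-diol | COc1cc(O)c(OC)c(O)c1
F5 | step 5 | 1-(2,4-dihydroxy-3,6-dimethoxyphenyl)ethan-1-one | CC(=O)c1c(O)c(OC)c(O)cc1OC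
F6 | step 6 | 3-[3,6-dimethoxy-2,4-bis(methoxymethoxy)phenyl]-3-oxopropanal | O=CCC(=O)c1c(OCOC)c(OC)c(OCOC)cc1OC
F7 | step 6 | 3-(2,4-dihydroxy-3,6-dimethoxyphenyl)-3-oxopropanal | O=CCC(=O)c1c(O)c(OC)c(O)cc1OC
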